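## Retrosynthetic overview

1. Target 16 ⇐ ten-membered 1,6-dione 15 by a transannular, deconjugative aldol (C5 → C1). One bond closes the five- and seven-membered rings and sets the C1 carbinol, H-5 and the exocyclic C4=C15 alkene; this is the aldol counterpart of the biogenetic germacrane → guaiane closure.
2. 15 ⇐ germacrene triol 14 (double oxidation) ⇐ ten-membered ring by C6–C7 closure, the bond made by the farnesyl C1–C10 cyclisation in the biosynthesis (allylchromium + enal).
3. Open-chain precursor 12 ⇐ 8-hydroxyfarnesyl skeleton: the C9 and C10 oxygens come from a Sharpless kinetic-resolution epoxidation followed by invertive epoxide hydrolysis; the angelate is put on before ring closure.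
4. Chain ⇐ geranyl acetate (SeO2 oxidation of the terminal E-methyl) + prenyl chloride + angelic acid.
5. Ring order: ten-membered carbocycle first (step 8), then the 5/7 bicycle by the transannular bond (step 10).

Assumption: the target is taken as drawn, (1R,5S,7R,9R,10S) in guaiane numbering (C1/C5 ring fusion, C6 ketone, C7 isopropyl, C9 angelate, C10 methyl carbinol, C15 exocyclic CH2); ring compounds carry these atom numbers, and open-chain compounds are named with farnesane chain numbers (chain C1, C2, C3, C6, C7, C8, C10 = guaiane C6, C5, C4, C1, C10, C9, C7).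

## Route

Step 1
Reactants: 1 geranyl acetate
Product: 3 (2E,6E)-3,7-dimethyl-8-oxoocta-2,6-dien-1-yl acetate, via 8-hydroxygeranyl acetate 2 (not isolated)
Conditions: SeO2 (0.3 equiv), t-BuOOH (3 equiv), salicylic acid (0.1 equiv), CH2Cl2, rt; filter; MnO2 (15 equiv), CH2Cl2, rt
Reagents that add atoms: tert-butyl hydroperoxide, CC(C)(C)OO
Why: SeO2-catalysed allylic oxidation (ene reaction, then 2,3-sigmatropic shift) takes the E-methyl of the electron-rich terminal alkene (the other alkene is deactivated by the allylic acetate), and MnO2 converts the alcohol/aldehyde mixture into the single (E)-enal; no stereocentre is formed.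

Step 2
Reactants: 3 (2E,6E)-3,7-dimethyl-8-oxoocta-2,6-dien-1-yl acetate; 4 prenyl chloride
Product: 5 rac-(2E,6E)-8-hydroxy-3,7,11-trimethyldodeca-2,6,10-trien-1-yl acetate
Conditions: 4, active barium (Ba, Rieke type), THF, −78 °C; then 3, −78 °C; aq. NH4Cl
Reagents that add atoms: none
Why: Allylbarium (Yamamoto) 1,2-addition: prenylbarium chloride reacts at its unsubstituted α-carbon, so the linear homoprenyl carbinol forms instead of the reverse-prenyl isomer, and at −78 °C the acetate is untouched; the new carbinol centre is racemic and is resolved in step 3.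

Step 3
Reactants: 5 rac-(2E,6E)-8-hydroxy-3,7,11-trimethyldodeca-2,6,10-trien-1-yl acetate
Product: 6 (2E,6R,7R,8R)-6,7-epoxy-8-hydroxy-3,7,11-trimethyldodeca-2,10-dien-1-yl acetate
Conditions: Ti(OiPr)4 (10 mol %), D-(−)-diisopropyl tartrate (15 mol %), t-BuOOH (0.6 equiv), 4 Å MS, CH2Cl2, −20 °C, stopped near 50% conversion
Reagents that add atoms: tert-butyl hydroperoxide, CC(C)(C)OO
Why: Sharpless asymmetric epoxidation run as a kinetic resolution: with the D-(−)-tartrate the (8R)-alcohol is the fast enantiomer and gives the erythro (anti) epoxy alcohol (expected ≥95% ee, dr >20:1, at most 50% yield, the (8S)-alcohol stays behind), which fixes guaiane C9 and, as the epoxide, the precursor of C10; only the allylic-alcohol alkene is epoxidised.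

Step 4
Reactants: 6 (2E,6R,7R,8R)-6,7-epoxy-8-hydroxy-3,7,11-trimethyldodeca-2,10-dien-1-yl acetate; 7 angelic acid
Product: 8 (2E,6R,7S,8R)-1-acetoxy-6,7-epoxy-3,7,11-trimethyldodeca-2,10-dien-8-yl (2Z)-2-methylbut-2-enoate
Conditions: 7, 2,4,6-trichlorobenzoyl chloride, Et3N, toluene, rt; then 6, toluene, 75 °C
Reagents that add atoms: none
Why: Yamaguchi mixed-anhydride esterification without DMAP, the usual way to angeloylate a hindered secondary alcohol without Z→E isomerisation; no centre changes (the C7 descriptor becomes S only through the changed CIP ranking).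

Step 5
Reactants: 8 (2E,6R,7S,8R)-1-acetoxy-6,7-epoxy-3,7,11-trimethyldodeca-2,10-dien-8-yl (2Z)-2-methylbut-2-enoate
Product: 10 (2E,6R,7S,8R)-6,7-epoxy-3,7,11-trimethyl-1-oxododeca-2,10-dien-8-yl (2Z)-2-methylbut-2-enoate, via deacetylated allylic alcohol 9 (not isolated)
Conditions: Novozym 435 (immobilised lipase B of Candida antarctica), MeOH (5 equiv), MTBE, 30 °C; filter; MnO2 (15 equiv), CH2Cl2, rt
Reagents that add atoms: none
Why: Lipase-catalysed transesterification removes only the unhindered primary acetate (hindered conjugated angelate and epoxide stay), and MnO2 oxidises the resulting primary allylic alcohol to the (E)-enal; no stereocentre is touched.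

Step 6
Reactants: 10 (2E,6R,7S,8R)-6,7-epoxy-3,7,11-trimethyl-1-oxododeca-2,10-dien-8-yl (2Z)-2-methylbut-2-enoate
Product: 11 (2E,6R,7S,8R,10RS)-10-chloro-6,7-epoxy-3,7,11-trimethyl-1-oxododeca-2,11-dien-8-yl (2Z)-2-methylbut-2-enoate
Conditions: NCS (1.1 equiv), PhSeCl (10 mol %), CH2Cl2, rt
Reagents that add atoms: N-chlorosuccinimide, O=C1CCC(=O)N1Cl
Why: Selenium-catalysed ene-type allylic chlorination with allylic transposition attacks the only electron-rich alkene (the enal and angelate alkenes are electron-poor) and gives the secondary allylic chloride with an isopropenyl end, as used on farnesyl substrates; both chloride epimers form and the centre is removed in step 8.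

Step 7
Reactants: 11 (2E,6R,7S,8R,10RS)-10-chloro-6,7-epoxy-3,7,11-trimethyl-1-oxododeca-2,11-dien-8-yl (2Z)-2-methylbut-2-enoate
Product: 12 (2E,6R,7R,8R,10RS)-10-chloro-6,7-dihydroxy-3,7,11-trimethyl-1-oxododeca-2,11-dien-8-yl (2Z)-2-methylbut-2-enoate
Conditions: HClO4 (5 mol %, 0.1 M aq.), THF–H2O 3:1, 0 °C; NaHCO3; used at once
Reagents that add atoms: water, O
Why: Acid-catalysed epoxide hydrolysis opens the tertiary carbon with inversion, by water directly or through the five-membered acyloxonium ion of the neighbouring angelate (hydrolysed with the acyl group returning to the secondary oxygen), so the erythro epoxide becomes the threo 8,9-dioxygen pattern and guaiane C10 is set; the chain C6 carbinol keeps its oxygen and is oxidised later.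

Step 8
Reactants: 12 (2E,6R,7R,8R,10RS)-10-chloro-6,7-dihydroxy-3,7,11-trimethyl-1-oxododeca-2,11-dien-8-yl (2Z)-2-methylbut-2-enoate
Product: 13 (1R,4E,6S,7R,9R,10R)-1,6,10-trihydroxygermacra-4,11-dien-9-yl (2Z)-2-methylbut-2-enoate
Conditions: CrCl2 (8 equiv), LiI (0.2 equiv), THF–DMF 4:1, rt, 12 added by syringe pump over 12 h (final 0.003 M)
Reagents that add atoms: none
Why: Intramolecular Nozaki–Hiyama–Kishi allylation (precedented for farnesal-type ten-membered closures) forms the C6–C7 bond, the farnesyl C1–C10 bond of the biogenesis, through a chair six-membered transition state that gives the 6,7-anti product; the allylchromium adds only to the aldehyde and tolerates free hydroxyls and the ester, and C7 is expected mainly R because isopropenyl and the C9 acyloxy group can both sit pseudo-equatorially (cis-1,3), the minor C7 epimer being removed by chromatography.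

Step 9
Reactants: 13 (1R,4E,6S,7R,9R,10R)-1,6,10-trihydroxygermacra-4,11-dien-9-yl (2Z)-2-methylbut-2-enoate
Product: 14 (1R,4E,6R,7R,9R,10R)-1,6,10-trihydroxygermacr-4-en-9-yl (2Z)-2-methylbut-2-enoate
Conditions: H2 (1 atm), RhCl(PPh3)3 (5 mol %), benzene–EtOH 1:1, rt
Reagents that add atoms: none
Why: Wilkinson hydrogenation reduces the 1,1-disubstituted isopropenyl alkene much faster than the trisubstituted ring alkene or the conjugated trisubstituted angelate; no new stereocentre (C6 becomes R by CIP ranking only).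

Step 10
Reactants: 14 (1R,4E,6R,7R,9R,10R)-1,6,10-trihydroxygermacr-4-en-9-yl (2Z)-2-methylbut-2-enoate
Product: 16 (1R,5S,7R,9R,10S)-1,10-dihydroxy-6-oxoguai-4(15)-en-9-yl (2Z)-2-methylbut-2-enoate (target), via germacrene-1,6-dione 15 (not isolated)
Conditions: IBX (3.5 equiv), DMSO, rt; EtOAc/water extraction; crude 15, MgBr2·OEt2 (2 equiv), Et3N (3 equiv), CH2Cl2, −20 to 0 °C; pH 7 buffer
Reagents that add atoms: none
Why: Proposed new method: IBX oxidises both secondary carbinols (allylic C6 to the enone, C1 of the glycol to the α-ketol without glycol cleavage), and the ten-membered dione 15 then closes by a transannular deconjugative aldol in which Et3N deprotonates the Mg-bound enone at C15 (the γ-methyl cis to the carbonyl) and the extended enolate attacks through its α-carbon C5 the C1 ketone held in a five-ring Mg chelate with the C10 hydroxyl, so that C5 can only arrive from the C9 side and the new C1 hydroxyl ends cis to the C10 hydroxyl, while the Mg-bridged chair-like closure and easy re-enolisation at C5 are expected to put H-5 anti to the C1 oxygen (trans-fused bicycle with isopropyl, angelate and C10 hydroxyl pseudo-equatorial), attack of C2 on C6 being impossible (E-alkene in a five-membered ring) and attack from the tertiary C7 disfavoured (three contiguous fully substituted carbons); the closest known reactions are the transannular aldol of cyclodecane-1,6-diones to hydroazulenones, the α-selective aldol of metal dienolates and MgX2–amine soft-enolisation aldols.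

## Compound list

1 | geranyl acetate | CC(=O)OC/C=C(\C)CCC=C(C)C | starting material
2 | (2E,6E)-8-hydroxy-3,7-dimethylocta-2,6-dien-1-yl acetate (8-hydroxygeranyl acetate) | CC(=O)OC/C=C(\C)CC/C=C(\C)CO | intermediate (not isolated)
3 | (2E,6E)-3,7-dimethyl-8-oxoocta-2,6-dien-1-yl acetate | CC(=O)OC/C=C(\C)CC/C=C(\C)C=O | intermediate
4 | prenyl chloride (1-chloro-3-methylbut-2-ene) | CC(C)=CCCl | starting material
5 | rac-(2E,6E)-8-hydroxy-3,7,11-trimethyldodeca-2,6,10-trien-1-yl acetate (racemate) | CC(=O)OC/C=C(\C)CC/C=C(\C)C(O)CC=C(C)C | intermediate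
6 | (2E,6R,7R,8R)-6,7-epoxy-8-hydroxy-3,7,11-trimethyldodeca-2,10-dien-1-yl acetate | CC(=O)OC/C=C(\C)CC[C@H]1O[C@]1(C)[C@H](O)CC=C(C)C | intermediate
7 | angelic acid, (2Z)-2-methylbut-2-enoic acid | OC(=O)/C(C)=C\C | starting material
8 | (2E,6R,7S,8R)-1-acetoxy-6,7-epoxy-3,7,11-trimethyldodeca-2,10-dien-8-yl (2Z)-2-methylbut-2-enoate | CC(=O)OC/C=C(\C)CC[C@H]1O[C@]1(C)[C@H](OC(=O)/C(C)=C\C)CC=C(C)C | intermediate
9 | (2E,6R,7S,8R)-6,7-epoxy-1-hydroxy-3,7,11-trimethyldodeca-2,10-dien-8-yl (2Z)-2-methylbut-2-enoate | OC/C=C(\C)CC[C@H]1O[C@]1(C)[C@H](OC(=O)/C(C)=C\C)CC=C(C)C | intermediate (not isolated)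
10 | (2E,6R,7S,8R)-6,7-epoxy-3,7,11-trimethyl-1-oxododeca-2,10-dien-8-yl (2Z)-2-methylbut-2-enoate | O=C/C=C(\C)CC[C@H]1O[C@]1(C)[C@H](OC(=O)/C(C)=C\C)CC=C(C)C | intermediate
11 | (2E,6R,7S,8R,10RS)-10-chloro-6,7-epoxy-3,7,11-trimethyl-1-oxododeca-2,11-dien-8-yl (2Z)-2-methylbut-2-enoate (both C10 epimers) | O=C/C=C(\C)CC[C@H]1O[C@]1(C)[C@H](OC(=O)/C(C)=C\C)CC(Cl)C(C)=C | intermediate
12 | (2E,6R,7R,8R,10RS)-10-chloro-6,7-dihydroxy-3,7,11-trimethyl-1-oxododeca-2,11-dien-8-yl (2Z)-2-methylbut-2-enoate (both C10 epimers) | O=C/C=C(\C)CC[C@@H](O)[C@@](C)(O)[C@H](OC(=O)/C(C)=C\C)CC(Cl)C(C)=C | intermediate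
13 | (1R,4E,6S,7R,9R,10R)-1,6,10-trihydroxygermacra-4,11-dien-9-yl (2Z)-2-methylbut-2-enoate | O[C@H]1/C=C(\C)CC[C@@H](O)[C@@](C)(O)[C@H](OC(=O)/C(C)=C\C)C[C@@H]1C(C)=C | intermediate
14 | (1R,4E,6R,7R,9R,10R)-1,6,10-trihydroxygermacr-4-en-9-yl (2Z)-2-methylbut-2-enoate | O[C@H]1/C=C(\C)CC[C@@H](O)[C@@](C)(O)[C@H](OC(=O)/C(C)=C\C)C[C@@H]1C(C)C | intermediate
15 | (4E,7R,9R,10S)-10-hydroxy-1,6-dioxogermacr-4-en-9-yl (2Z)-2-methylbut-2-enoate | O=C1/C=C(\C)CCC(=O)[C@@](C)(O)[C@H](OC(=O)/C(C)=C\C)C[C@@H]1C(C)C | intermediate (not isolated)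
16 | (1R,5S,7R,9R,10S)-1,10-dihydroxy-6-oxoguai-4(15)-en-9-yl (2Z)-2-methylbut-2-enoate | C=C1CC[C@@]2(O)[C@H]1C(=O)[C@@H](C(C)C)C[C@@H](OC(=O)/C(C)=C\C)[C@]2(C)O | target

## Step count and risks

Total step count: 10. Longest linear sequence: 10 steps (1 → 16); 4 and 7 are bought.

Steps most likely to fail:

**Step 10 (oxidation and transannular aldol).** The enolisation may go to C7 instead of C15, the aldol may give the cis-fused C5 epimer, or the adduct may dehydrate or move the alkene into conjugation.

**Step 8 (ten-membered ring closure).** Oligomerisation, protonolysis of the allylchromium by the free diol, ether formation from the 4-chloro alcohol or poor C7 selectivity could spoil it. Fallback: mask the diol and use a catalytic π-allyl umpolung. It sets out from 12. 2,2-Dimethoxypropane and PPTS in CH2Cl2 give the 6,7-O-isopropylidene acetal of 12 F1. PdCl2(PPh3)2 (10 mol %), Et2Zn (4 equiv) and K2CO3 in DMA at rt under high dilution close the ring through the allylzinc to the 1,10-O-isopropylidene acetal of 13 F2. 80% aqueous AcOH at 40 °C removes the acetal and comes back to the route at 13.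

**Step 7 (invertive epoxide hydrolysis).** Water could attack C6 of the chain instead of C7 (which would give the C10 epimer of the target series), the angelate could migrate or isomerise through the acyloxonium ion, and the chloro diol could cyclise. Fallback: close the ring first and open the epoxide in the macrocycle after the alkene has been deactivated as an enone. It sets out from 11. CrCl2 under the conditions of step 8 gives (1R,4E,6S,7R,9R,10S)-1,10-epoxy-6-hydroxygermacra-4,11-dien-9-yl angelate F3. H2 with RhCl(PPh3)3 gives (1R,4E,6R,7R,9R,10S)-1,10-epoxy-6-hydroxygermacr-4-en-9-yl angelate F4. MnO2 gives (1R,4E,7R,9R,10S)-1,10-epoxy-6-oxogermacr-4-en-9-yl angelate F5. HClO4 (cat.) in THF–H2O at 0 °C then opens the epoxide with inversion at C10 to (1R,4E,7R,9R,10R)-1,10-dihydroxy-6-oxogermacr-4-en-9-yl angelate F6. IBX in DMSO comes back to the route at 15.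

## Further compounds

F1 | step 8 | 6,7-O-isopropylidene acetal of 12 (stereocentres as in 12) | O=C/C=C(\C)CC[C@H]1OC(C)(C)O[C@@]1(C)[C@H](OC(=O)/C(C)=C\C)CC(Cl)C(C)=C
F2 | step 8 | 1,10-O-isopropylidene acetal of 13 (stereocentres as in 13) | O[C@H]1/C=C(\C)CC[C@H]2OC(C)(C)O[C@@]2(C)[C@H](OC(=O)/C(C)=C\C)C[C@@H]1C(C)=C
F3 | step 7 | (1R,4E,6S,7R,9R,10S)-1,10-epoxy-6-hydroxygermacra-4,11-dien-9-yl (2Z)-2-methylbut-2-enoate | O[C@H]1/C=C(\C)CC[C@H]2O[C@]2(C)[C@H](OC(=O)/C(C)=C\C)C[C@@H]1C(C)=C
F4 | step 7 | (1R,4E,6R,7R,9R,10S)-1,10-epoxy-6-hydroxygermacr-4-en-9-yl (2Z)-2-methylbut-2-enoate | O[C@H]1/C=C(\C)CC[C@H]2O[C@]2(C)[C@H](OC(=O)/C(C)=C\C)C[C@@H]1C(C)C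
F5 | step 7 | (1R,4E,7R,9R,10S)-1,10-epoxy-6-oxogermacr-4-en-9-yl (2Z)-2-methylbut-2-enoate | O=C1/C=C(\C)CC[C@H]2O[C@]2(C)[C@H](OC(=O)/C(C)=C\C)C[C@@H]1C(C)C
F6 | step 7 | (1R,4E,7R,9R,10R)-1,10-dihydroxy-6-oxogermacr-4-en-9-yl (2Z)-2-methylbut-2-enoate | O=C1/C=C(\C)CC[C@@H](O)[C@@](C)(O)[C@H](OC(=O)/C(C)=C\C)C[C@@H]1C(C)C
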